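The earlier runs and the new flask come from a simulation with made-up constants; noise was put on by code.

Add the target and starting material columns of each run together before you look at any rate.

in all of them: free catalyst 2.3 mM; stray impurity 0.32 mM
- maple: starting material 12 mM; capture agent 0.80 mM; protic impurity 0.60 mM; temperature −20 °C; run made earlier
- elm: starting material 12 mM; capture agent 1.8 mM; protic impurity 0.60 mM; temperature 13 °C; run made earlier
- larch: starting material 24 mM; capture agent 1.2 mM; protic impurity 0.60 mM; temperature −20 °C; run made earlier
- midnight: starting material 12 mM; capture agent 1.20 mM; protic impurity 0.600 mM; temperature −35 °C; time 20 h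
- noon: starting material 12 mM; capture agent 1.20 mM; protic impurity 0.600 mM; temperature 25 °C; time 20 h
- dusk: starting material 12 mM; capture agent 1.20 mM; protic impurity 0.600 mM; temperature 5 °C; time 20 h
- winter: starting material 12 mM; capture agent 1.20 mM; protic impurity 0.600 mM; temperature −15 °C; time 20 h

- maple (time / h: target / %, starting material / %): 2.50: 0.7, 82.1; 5.00: 0.2, 79.3; 8.00: 1.4, 78.8; 10.0: 1.5, 76.8; 12.0: 2.9, 77.8
- elm (time / h: target / %, starting material / %): 0.500: 9.4, 70.4; 1.00: 18.6, 61.6; 1.33: 24.7, 55.7; 2.00: 32.2, 47.0; 2.50: 37.6, 41.8
- larch (time / h: target / %, starting material / %): 2.50: 0.7, 89.4; 5.00: 0.7, 88.6; 8.00: 1.5, 88.4; 10.0: 1.3, 88.6; 12.0: 1.5, 88.2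

(each reading ± 0.5 percentage points)

- the numbers in the tables scatter by 0.5 percentage points (one standard deviation)

* the flask that comes out highest in amount of target, in percent of the starting material charged, or "all alike" when all lie within 1.5 percentage points (midnight / noon / dusk / winter / all alike)
* target at the end, in percent of the starting material charged, midnight
* target at the end, in percent of the starting material charged, noon
* target at the end, in percent of the starting material charged, dusk
* target at the end, in percent of the starting material charged, winter

Start with elm. Its first row sums to 79.8% and its last row to 79.4%, so the sum stands still while target climbs to 37.6%. The missing part is 2.47 mM. Now read larch: its last row misses a smaller percentage, 10.3%, but the charge is twice as large, so you again get 2.47 mM.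

So take the gap as a fixed amount with two parts: one starting material lost to each protic impurity, and one sitting on each free catalyst that stray impurity has not taken, which together allow 2.58 mM against the gap read above. A working catalyst hands back what it holds, which makes the part on the catalyst a loan. What can stay away for good is one starting material per protic impurity and one per capture agent, and a capture agent needs a catalyst to sit on, so its share is capped by free catalyst less stray impurity, 1.98 mM. For these recipes that gives 15.0%, and this share of the charge kept for good is the toll.

My reckoning is therefore that a finished flask ends at 85.0% of target or a little above. Elm made 37.6% in 2.50 h and maple 2.9% in 12.0 h, so I expect noon, warmer than elm, to finish and lead, with dusk close behind and midnight and winter far short.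

The forecast names noon, with 0.1% for midnight, 79% for noon, 73% for dusk and 5% for winter, on its own ground of "leaving a ceiling near 80%", so its noon stands below my figure.

The flasks give 0.171% for midnight, 88.0% for noon, 81.0% for dusk and 8.42% for winter, and noon is highest.

    catalyst intermediate A → catalyst intermediate B (k = 0.120 /min, Ea = 84.0 kJ/mol)
    starting material + protic impurity → quenched substrate (k = 13.0 /M/min, Ea = 49.0 kJ/mol)
    catalyst intermediate A + capture agent → trapped intermediate (k = 14.0 /M/min, Ea = 49.0 kJ/mol)
    free catalyst + stray impurity → spent catalyst (k = 16000 /M/min, Ea = 38.0 kJ/mol)
    catalyst intermediate B → free catalyst + target (k = 5.00 /min, Ea = 79.0 kJ/mol)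
    starting material + free catalyst ⇌ catalyst intermediate A (K = 2200 /M, k = 98.0 /M/min, Ea = 56.0 kJ/mol, ΔH = −15.0 kJ/mol)
    (constants at 25 °C)

In noon, 0% of the starting material remains and 29% of the capture agent stands unbound, so the toll was not paid in full and target lands 3 percentage points above 85.0%. Now charge 4.8 mM of capture agent, the other charges held. The cap of 1.98 mM applies, the toll becomes 21.5%, and target plus starting material should stop at 78.5%. That flask shows 38.0% of target and 41% of starting material, together 79.0%, with 13.9% of its catalyst as spent catalyst and 86.1% as trapped intermediate, an off-cycle form.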